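Stage the second nucleophile and keep the first nucleophile whole at the start: that is the recipe to back among these flasks.

| setting | blue | grey | ochre | south-west | north | north-east | north-west |
|---|---|---|---|---|---|---|---|
| substrate | 0.047 M | 0.047 M | 0.047 M | 0.047 M | 0.047 M | 0.047 M | 0.047 M |
| first nucleophile | 0.0846 M | 0.12 M | 0.19 M | 0.0846 M (fed, over 50 h) | 0.0846 M | 0.0846 M (fed, over 50 h) | 0.0846 M |
| second nucleophile | 0.0329 M | 0.0329 M | 0.0329 M | 0.0329 M | 0.0329 M | 0.0329 M | 0.0329 M (in portions, 4, over 50 h) |
| capture agent | 0.94 mM | 0.94 mM | 0.94 mM | 0.940 mM | 0.940 mM | 0.940 mM | 0.940 mM |
| temperature | 45 °C | 56 °C | 45 °C | 50 °C | 50 °C |  | 50 °C |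
| remark | run made earlier | run made earlier | run made earlier | all else is in the flask from the start; the feed brings no volume worth counting | everything together at the start | the addition at 20 °C, then warmed to 50 °C; the feed brings no volume worth counting | first portion at the start, last at 50 h |
| time |  |  |  | 5.0 d | 5.0 d | 5.0 d | 5.0 d |

| run | time / d | target / % |
|---|---|---|
| blue | 0.250 | 10.3 |
| blue | 0.333 | 12.0 |
| blue | 0.500 | 18.1 |
| blue | 0.833 | 27.3 |
| blue | 1.25 | 37.6 |
| blue | 2.08 | 49.9 |
| blue | 3.00 | 60.4 |
| grey | 0.625 | 32.7 |
| grey | 1.25 | 51.4 |
| grey | 2.00 | 64.3 |
| grey | 3.00 | 74.0 |
| grey | 4.00 | 79.5 |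
| grey | 5.00 | 82.1 |
| ochre | 0.417 | 30.7 |
| ochre | 0.625 | 40.3 |
| ochre | 0.833 | 51.3 |
| ochre | 1.25 | 62.3 |
| ochre | 2.00 | 75.8 |
| ochre | 3.00 | 86.7 |
| ochre | 5.00 | 91.1 |

(readings scatter by 0.5 percentage points)

- steps under discussion: substrate <-> open intermediate; first nucleophile + open intermediate -> target; second nucleophile + open intermediate -> other capture product; open intermediate + capture agent -> trapped intermediate; open intermediate -> side product

- the flask with the highest amount of target, in percent of the substrate charged ("all alike" if they lie within 1.5 percentage points) (south-west / north / north-east / north-west / all alike)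
- final target, as a percentage of the substrate charged, in south-west
- final target, as a percentage of the substrate charged, in north
- final target, as a percentage of the substrate charged, in north-east
- final target, as a percentage of the substrate charged, in north-west

Substrate opens reversibly, and the open intermediate is shared among its capturing partners. The ochre run prices that competition. Its last reading, 91.1% of target at 5.00 d, is here taken as spent substrate, with [first nucleophile] at its mean over the run. That gives 0.0165 M for the break-even concentration c*, the [first nucleophile] at which target and the losses together form equally fast. It is a selectivity factor with a unit. The target share of converted substrate is then [first nucleophile]/([first nucleophile] + c*). This reckoning is my own, and it carries c* to 50 °C unchanged, which is a rough step.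

North starts at the full charge. Taking half of the substrate charge off it leaves a mean near 0.0611 M, so the share is 78.8%. Feeding the first nucleophile in south-west gives a mean near 0.0423 M during the feed, so its share of 72.0% is lower than north's. Staging in north-west holds the mean [second nucleophile] over the 50 h at half of its charge. The earlier runs held that charge at 0.0329 M, so they give no split of c*. With c* taken at half, a rough guess, the share in north-west is 88.1%, higher than north's. North-east feeds at 20 °C, colder than the earlier runs, so c* gives no number there. The clock then cuts each share by the substrate still unconverted.

The forecast says north-west leads, with 75% there, 72% in north, 65% in north-east and 63% in south-west. Of the cold feed it says “suppresses losses, but conversion is slower and warm time is shorter”.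

The most target stands in north-west: 74.5%, against 72.0% in north, 64.1% in north-east and 62.7% in south-west. North-west ends with 7.45% of other capture product, less than the 11.0% in north. In south-west, 15% of the substrate still stands at 5.00 d, so the share 72.0% on the converted remainder gives 61.2%, against the 62.7% found.

    substrate ⇌ open intermediate (K = 0.0220, k = 0.00635 /min, Ea = 100 kJ/mol, ΔH = −49.0 kJ/mol)
    first nucleophile + open intermediate → target (k = 0.195 /M/min, Ea = 53.0 kJ/mol)
    second nucleophile + open intermediate → other capture product (k = 0.0655 /M/min, Ea = 70.0 kJ/mol)
    open intermediate + capture agent → trapped intermediate (k = 0.00678 /M/min, Ea = 83.0 kJ/mol)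
    open intermediate → side product (k = 0.00102 /min, Ea = 98.0 kJ/mol)
    (constants at 50 °C)

A neighbour flask is north-west with 0.021 M of first nucleophile, and c* gives it a share of 56.0% at that charge. Computed, this neighbour flask ends with 27.7% of target and 45.8% of substrate left, so target is 51.0% of the converted substrate.

The data are simulated with made-up constants, noise included.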